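**Strategy.** The flavone is disconnected at C3: ring C (O1, C2, C3, C4, C4a, C8a) is a 2-aryl-3-oxybenzofuran into which one carbon has been inserted between the aryl-bearing C2 and the carbonyl carbon C4. Dibromocarbene addition to the enol ether double bond of a 3-silyloxy-2-arylbenzofuran, followed by opening of the cyclopropane, should form C2–C3 and C3–C4 and enlarge the furan to the pyranone in one operation. The precursor is the TBS enol ether of 4,5,6,7-tetramethoxy-2-(4-methoxyphenyl)benzofuran-3(2H)-one, made in four steps from 1,2,3,4-tetramethoxybenzene and 4-methoxyphenylacetic acid; hydrodebromination and chelation-controlled 5-O-demethylation finish the synthesis.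

Key step: step 5

Assumption: 1, 5 and 10 are bought; 7 and 8 (one stereocentre each) and 11 (two, cis-fused) are racemic, and the target has no stereocentre.

**Step 1**
Reactants: 1 1,2,3,4-tetramethoxybenzene
Product: 4 2,3,4,5-tetramethoxyphenol, via (2,3,4,5-tetramethoxyphenyl)lithium 2 (not isolated), via dimethyl (2,3,4,5-tetramethoxyphenyl)boronate 3 (not isolated)
Conditions: n-BuLi, TMEDA, THF, 0 °C; B(OMe)3, −78 °C to rt; then AcOH, 30% aq. H2O2, 0 °C to rt
Reagents that add atoms: hydrogen peroxide, OO
Why: Directed ortho-metalation next to a methoxy group (C5 and C6 of 1 are equivalent), borylation and oxidative 1,2-shift of the aryl group from boron to oxygen (lithiation–borylation–oxidation) should install the hydroxyl at the only kind of free ring position.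

**Step 2**
Reactants: 4 2,3,4,5-tetramethoxyphenol; 5 4-methoxyphenylacetic acid
Product: 6 1-(2-hydroxy-3,4,5,6-tetramethoxyphenyl)-2-(4-methoxyphenyl)ethan-1-one
Conditions: BF3·OEt2 (neat), 80 °C; then aq. NaOAc
Reagents that add atoms: none
Why: BF3-promoted Friedel–Crafts acylation of a phenol by an arylacetic acid (deoxybenzoin synthesis, O-acylation followed by a Fries-type shift) can only occur at C6, the one unsubstituted carbon, which is ortho to the hydroxyl and para to a methoxy group.

**Step 3**
Reactants: 6 1-(2-hydroxy-3,4,5,6-tetramethoxyphenyl)-2-(4-methoxyphenyl)ethan-1-one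
Product: 8 racemic 4,5,6,7-tetramethoxy-2-(4-methoxyphenyl)benzofuran-3(2H)-one, via benzylic bromo ketone 7 (not isolated)
Conditions: PhNMe3Br3 (1.0 equiv), THF, 0 °C to rt; then NaOAc, MeOH, rt, under Ar
Reagents that add atoms: none
Why: Tribromide bromination of the enol of the benzylic ketone followed by intramolecular Williamson etherification (5-exo-tet displacement of the benzylic bromide by the ortho phenoxide) is the classical coumaran-3-one synthesis from 2-hydroxyaryl ketones; the phenol ring has no free position, one equivalent of reagent is used, and the C2 stereocentre forms racemic and is removed in step 4.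

**Step 4**
Reactants: 8 racemic 4,5,6,7-tetramethoxy-2-(4-methoxyphenyl)benzofuran-3(2H)-one
Product: 9 tert-butyl{[4,5,6,7-tetramethoxy-2-(4-methoxyphenyl)benzofuran-3-yl]oxy}dimethylsilane
Conditions: TBSOTf, Et3N, CH2Cl2, 0 °C, under Ar
Reagents that add atoms: tert-butyldimethylsilyl trifluoromethanesulfonate (TBSOTf), CC(C)(C)[Si](C)(C)OS(=O)(=O)C(F)(F)F
Why: Silyl enol ether formation (soft enolisation by Et3N and the silyl triflate) should go on oxygen because O-silylation aromatises the furan ring, and it fixes the enol form and protects C2 from autoxidation.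

**Step 5**
Reactants: 9 tert-butyl{[4,5,6,7-tetramethoxy-2-(4-methoxyphenyl)benzofuran-3-yl]oxy}dimethylsilane; 10 bromoform
Product: 13 3-bromo-5,6,7,8-tetramethoxy-2-(4-methoxyphenyl)chromen-4-one, via gem-dibromocyclopropane 11 (not isolated), via 3-bromo-4-silyloxybenzopyrylium bromide 12 (not isolated)
Conditions: CHBr3 (3 equiv), KOtBu (4 equiv, added in portions), hexane–toluene, −20 °C to rt; then 1 M HCl, THF, rt
Reagents that add atoms: bromoform (compound 10), BrC(Br)Br
Why: Proposed new method: KOtBu converts bromoform by α-elimination into dibromocarbene, which should add [2+1] to the C2=C3 enol ether bond of 9 to give the cis-fused gem-dibromocyclopropane 11; loss of the endo bromide with concerted disrotatory cleavage of the former C2–C3 bond (cyclopropyl-to-allyl cation electrocyclic opening) then gives the aromatic 3-bromo-4-silyloxybenzopyrylium ion 12, from which tert-butoxide or bromide takes the silyl group to leave the 4-pyranone 13 with the carbene carbon as C3. The closest known reaction types are the dihalocarbene ring expansion of cyclic silyl enol ethers to 2-halo-2-enones and the Ciamician–Dennstedt expansion of indoles to 3-haloquinolines; their use on a 2-aryl-3-silyloxybenzofuran to make a flavone is the untested part. The pyranone ring is closed by ring enlargement and not by a cyclisation: the [2+1] addition makes C2–C3 and C3–C4 in a three-membered ring and the electrocyclic opening merges it with the furan into the six-membered ring, so no ring-closure rule is at stake. No stereocentre is created in 13; the two ring-fusion centres of 11 are transient and necessarily cis. The step needs chemoselectivity for the furan double bond over both methoxylated benzene rings and cleavage of the internal cyclopropane bond, and both are secured by O1 and the silyloxy oxygen, which make C2=C3 the most nucleophilic π bond and stabilise the developing cation at the two carbons that flank the inserted one. The TBS group is chosen because a silyl enol ether of this bulk should survive KOtBu in a hydrocarbon solvent yet be lost at once from the oxygen of the pyrylium ion.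

**Step 6**
Reactants: 13 3-bromo-5,6,7,8-tetramethoxy-2-(4-methoxyphenyl)chromen-4-one
Product: 14 5,6,7,8-tetramethoxy-2-(4-methoxyphenyl)chromen-4-one (tangeretin)
Conditions: Pd(OAc)2 (5 mol%), PPh3 (10 mol%), HCO2H, Et3N, DMF, 60 °C
Reagents that add atoms: none
Why: Palladium-catalysed formate hydrodehalogenation: zerovalent palladium formed in situ inserts into the C3–Br bond, formate replaces bromide, and decarboxylation followed by reductive elimination delivers hydrogen to C3 while the pyranone double bond and the aryl methyl ethers are untouched.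

**Step 7**
Reactants: 14 5,6,7,8-tetramethoxy-2-(4-methoxyphenyl)chromen-4-one
Product: 16 5-hydroxy-6,7,8-trimethoxy-2-(4-methoxyphenyl)chromen-4-one, via 5-O-dichloroboryl chelate 15 (not isolated)
Conditions: BCl3 (1 M in CH2Cl2, 1.5 equiv), CH2Cl2, −20 to 0 °C; then H2O, rt
Reagents that add atoms: none
Why: Chelation-controlled Lewis-acid ether cleavage: BCl3 binds the C4 carbonyl oxygen and the peri C5 methoxy oxygen in a six-membered chelate, so chloride removes only that methyl group (the standard selective 5-O-demethylation of polymethoxyflavones), and water frees the phenol from chelate 15.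

**Compound list**
1 | 1,2,3,4-tetramethoxybenzene | COc1ccc(OC)c(OC)c1OC | starting material
2 | (2,3,4,5-tetramethoxyphenyl)lithium | [Li]c1cc(OC)c(OC)c(OC)c1OC | intermediate (not isolated)
3 | dimethyl (2,3,4,5-tetramethoxyphenyl)boronate | COB(OC)c1cc(OC)c(OC)c(OC)c1OC | intermediate (not isolated)
4 | 2,3,4,5-tetramethoxyphenol | Oc1cc(OC)c(OC)c(OC)c1OC | intermediate
5 | 4-methoxyphenylacetic acid | COc1ccc(CC(=O)O)cc1 | starting material
6 | 1-(2-hydroxy-3,4,5,6-tetramethoxyphenyl)-2-(4-methoxyphenyl)ethan-1-one | COc1ccc(CC(=O)c2c(O)c(OC)c(OC)c(OC)c2OC)cc1 | intermediate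
7 | racemic 2-bromo-1-(2-hydroxy-3,4,5,6-tetramethoxyphenyl)-2-(4-methoxyphenyl)ethan-1-one | COc1ccc(C(Br)C(=O)c2c(O)c(OC)c(OC)c(OC)c2OC)cc1 | intermediate (not isolated)
8 | racemic 4,5,6,7-tetramethoxy-2-(4-methoxyphenyl)benzofuran-3(2H)-one | COc1ccc(C2Oc3c(OC)c(OC)c(OC)c(OC)c3C2=O)cc1 | intermediate
9 | tert-butyl{[4,5,6,7-tetramethoxy-2-(4-methoxyphenyl)benzofuran-3-yl]oxy}dimethylsilane | COc1ccc(-c2oc3c(OC)c(OC)c(OC)c(OC)c3c2O[Si](C)(C)C(C)(C)C)cc1 | intermediate
10 | bromoform | BrC(Br)Br | starting material
11 | racemic cis-fused 1,1-dibromo-6b-[(tert-butyldimethylsilyl)oxy]-3,4,5,6-tetramethoxy-1a-(4-methoxyphenyl)-1a,6b-dihydro-1H-cyclopropa[b]benzofuran | COc1ccc(cc1)C12Oc3c(OC)c(OC)c(OC)c(OC)c3C1(O[Si](C)(C)C(C)(C)C)C2(Br)Br | intermediate (not isolated)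
12 | 3-bromo-4-[(tert-butyldimethylsilyl)oxy]-5,6,7,8-tetramethoxy-2-(4-methoxyphenyl)chromenylium bromide | COc1ccc(cc1)-c1[o+]c2c(OC)c(OC)c(OC)c(OC)c2c(O[Si](C)(C)C(C)(C)C)c1Br.[Br-] | intermediate (not isolated)
13 | 3-bromo-5,6,7,8-tetramethoxy-2-(4-methoxyphenyl)chromen-4-one | COc1ccc(-c2oc3c(OC)c(OC)c(OC)c(OC)c3c(=O)c2Br)cc1 | intermediate
14 | 5,6,7,8-tetramethoxy-2-(4-methoxyphenyl)chromen-4-one (tangeretin) | COc1ccc(-c2cc(=O)c3c(OC)c(OC)c(OC)c(OC)c3o2)cc1 | intermediate
15 | 5-[(dichloroboranyl)oxy]-6,7,8-trimethoxy-2-(4-methoxyphenyl)chromen-4-one, boron chelated by the C4 carbonyl oxygen | COc1ccc(-c2cc(=O)c3c(OB(Cl)Cl)c(OC)c(OC)c(OC)c3o2)cc1 | intermediate (not isolated)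
16 | 5-hydroxy-6,7,8-trimethoxy-2-(4-methoxyphenyl)chromen-4-one | COc1ccc(-c2cc(=O)c3c(O)c(OC)c(OC)c(OC)c3o2)cc1 | target

**Total step count:** 7
**Longest linear sequence:** 7 steps (1 → 4 → 6 → 8 → 9 → 13 → 14 → 16)

**Steps most likely to fail**

1. Step 5 (proposed new method). The silyl enol ether may be cleaved by tert-butoxide before the carbene arrives, so that the resulting enolate is alkylated at C2 instead of being ring-expanded. The carbene may also fail to add to the crowded tetrasubstituted double bond. Fallback by known chemistry, setting out from phenol 4 and rejoining at flavone 14: Friedel–Crafts acetylation of 4 (AcOH, BF3·OEt2, 80 °C) should give 1-(2-hydroxy-3,4,5,6-tetramethoxyphenyl)ethan-1-one F1. Claisen–Schmidt condensation of this ketone with 4-methoxybenzaldehyde (KOH, EtOH, rt) should give (E)-1-(2-hydroxy-3,4,5,6-tetramethoxyphenyl)-3-(4-methoxyphenyl)prop-2-en-1-one F2. Oxidative cyclisation of the 2'-hydroxychalcone (catalytic I2, DMSO, 120 °C) should give 14, which then enters step 7.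

2. Step 3. A second bromination at C2 may follow ring closure, the tribromide may attack the electron-rich rings, and the product may autoxidise at C2 under the basic closing conditions. Fallback without electrophilic bromine, setting out from 6 and rejoining at 8: Regitz diazo transfer to the activated benzylic methylene (p-ABSA, DBU, MeCN, 0 °C to rt) should give 2-diazo-1-(2-hydroxy-3,4,5,6-tetramethoxyphenyl)-2-(4-methoxyphenyl)ethan-1-one F3. Carbenoid O–H insertion into the ortho phenol (Rh2(OAc)4, 1 mol%, CH2Cl2, rt) should close the furanone ring under neutral conditions to give 8.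

3. Step 2. Acylation at the carbon flanked by the hydroxyl and a methoxy group may be slow, and prolonged heating with the Lewis acid may cleave the methyl ether next to the new carbonyl. Fallback that forms the C–O bond first, setting out from 4 and rejoining at 8 (6 and step 3 are bypassed): commercial methyl 2-(4-methoxyphenyl)acetate is brominated at the benzylic carbon (NBS, AIBN, PhCF3, 80 °C) to racemic methyl 2-bromo-2-(4-methoxyphenyl)acetate F4. Williamson etherification of 4 with this bromide (K2CO3, acetone, rt to 50 °C) should give racemic methyl 2-(4-methoxyphenyl)-2-(2,3,4,5-tetramethoxyphenoxy)acetate F5. Saponification (LiOH, THF/H2O, rt; then HCl) should give racemic 2-(4-methoxyphenyl)-2-(2,3,4,5-tetramethoxyphenoxy)acetic acid F6. Intramolecular Friedel–Crafts acylation through the mixed anhydride (TFAA, CH2Cl2, 0 °C to rt) onto the free ortho carbon should give 8.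

**Further compounds**
F1 | step 5 | 1-(2-hydroxy-3,4,5,6-tetramethoxyphenyl)ethan-1-one | CC(=O)c1c(O)c(OC)c(OC)c(OC)c1OC
F2 | step 5 | (E)-1-(2-hydroxy-3,4,5,6-tetramethoxyphenyl)-3-(4-methoxyphenyl)prop-2-en-1-one | COc1ccc(/C=C/C(=O)c2c(O)c(OC)c(OC)c(OC)c2OC)cc1
F3 | step 3 | 2-diazo-1-(2-hydroxy-3,4,5,6-tetramethoxyphenyl)-2-(4-methoxyphenyl)ethan-1-one | COc1ccc(C(=[N+]=[N-])C(=O)c2c(O)c(OC)c(OC)c(OC)c2OC)cc1
F4 | step 2 | racemic methyl 2-bromo-2-(4-methoxyphenyl)acetate | COC(=O)C(Br)c1ccc(OC)cc1
F5 | step 2 | racemic methyl 2-(4-methoxyphenyl)-2-(2,3,4,5-tetramethoxyphenoxy)acetate | COC(=O)C(Oc1cc(OC)c(OC)c(OC)c1OC)c1ccc(OC)cc1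
F6 | step 2 | racemic 2-(4-methoxyphenyl)-2-(2,3,4,5-tetramethoxyphenoxy)acetic acid | OC(=O)C(Oc1cc(OC)c(OC)c(OC)c1OC)c1ccc(OC)cc1
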